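Every part of the charge stands as substrate, intermediate or target, and at 1.00 equiv of second reagent each target takes one unit from a pool that began equal to the substrate, so the unspent pool, in whatever form it sits, is taken as the charge less the target.

in all of them: substrate 0.25 M; gas 9.6 mM (held)

| flask | second reagent | remark | time |
|---|---|---|---|
| north-west | 1 equiv | the very flask that is asked about, followed so far |  |
| flask | 1.00 equiv |  | 2.5 h |

north-west run (percent of the substrate charged)

| time / min | intermediate / % | target / % |
|---|---|---|
| 10.0 | 19.7 | 7.7 |
| 15.0 | 26.6 | 15.2 |
| 25.0 | 37.4 | 31.5 |
| 40.0 | 41.3 | 53.0 |
| 60.0 | 29.6 | 71.0 |

(each reading ± 0.5 percentage points)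

- at the start none of the gas is in solution

- time up to 2.5 h at which intermediate stands highest
- the amount of intermediate, in percent of the substrate charged, at that time

What has been used up? Intermediate plus target in the north-west run reaches 100.6% at 60.0 min, which is the whole charge within the scatter.

How fast does target form? From 25.0 min to 40.0 min its rise, divided by the mean intermediate and the mean unspent pool, both as fractions of the charge, gives 0.0631 min⁻¹, the pool constant, a reading that says how quickly a given intermediate and pool make target.

Is that one lucky window? The next window, up to 60.0 min, gives 0.0668 min⁻¹, close enough to carry.

Where is the top? In the first window the charge is used at 0.0169 min⁻¹, faster than target forms at 0.0143 min⁻¹, so intermediate is still climbing on average, but in the second window it falls, and I commit to a top near 40.0 min, a little above the reading of 41.3%.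

The forecast says 0.6 h and 42%: “Intermediate peaks when substrate use equals target formation”.

The flask gives 0.627 h and 41.9%.

    substrate + coupling partner → intermediate (k = 0.500 L mol⁻¹ s⁻¹)
    second reagent + intermediate → target (k = 0.0120 L mol⁻¹ s⁻¹)
    gas ⇌ coupling partner, rate k3*(csat - [coupling partner]) (kL = 0.0140 s⁻¹)
    second reagent ⇌ dormant form (K = 1.60, k = 0.00500 s⁻¹)

Second reagent and dormant form relax towards each other with a half-life of 1.42 min, far shorter than the 2.5 h allowed, so I count them as one pool. In the neighbouring flask with 0.400 equiv of second reagent, that pool decays in a pseudo-first-order way while intermediate stays high, and at 60.2% of intermediate the pool constant gives a half-life of 18.2 min, shorter than the 2.5 h allowed. Target should therefore end just under the charge of second reagent, with the rest of the substrate as intermediate. That neighbouring flask tops out at 69.7% of intermediate and holds 39.8% of target and 60.2% of intermediate at 2.50 h.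

The readings come from a simulation from invented constants, and the scatter is random.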